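**Retrosynthetic overview**

- Ester C–O: target ⇐ azulene-3,4-diol + 4-methoxybenzoyl chloride. The seven-membered ring is closed last, at C5=C6, by ring-closing metathesis of a vinyl carbinol / isopropenyl diene.
- The diene-diol ⇐ bicyclic α-hydroxy-γ-lactone (partial reduction, methylenation). The tertiary carbinol C-3 ⇐ isopropyl addition to a cyclopentanone, which lactonises.
- The five-membered ring is closed first, at C2–C3, by intramolecular hydroacylation of a 3,3-disubstituted 4-pentenal.
- Key bond C3a–C8a: chelated dianion Ireland–Claisen [3,3] rearrangement of an allyl (R)-malate. The bought carbinol (C-4) sets C-3a, and the chair transition state sets the quaternary C-8a.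
- Building blocks: (R)-malic acid, (2E)-3,6-dimethylhepta-2,6-dien-1-ol (two steps from hex-5-yn-2-one), 4-methoxybenzoyl chloride.

Assumption: (R)-malic acid (D-malic acid) is taken as an inexpensive commercial chiral-pool acid; C-numbers are the azulene locants of the target name.

**Route**

Step 1
Reactants: 1 hex-5-yn-2-one
Product: 2 2-methylhex-1-en-5-yne
Conditions: Ph3PCH3Br, KOtBu, Et2O, 0 → 25 °C
Reagents that add atoms: methyltriphenylphosphonium bromide, C[P+](c1ccccc1)(c1ccccc1)c1ccccc1.[Br-]
Why: Wittig methylenation converts the methyl ketone into the 1,1-disubstituted alkene that later serves as the metathesis partner, and the ylide is too weak a base to deprotonate the terminal alkyne.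

Step 2
Reactants: 2 2-methylhex-1-en-5-yne
Product: 4 (2E)-3,6-dimethylhepta-2,6-dien-1-ol, via alkenylalane 3 (not isolated)
Conditions: AlMe3 (2 equiv), Cp2ZrCl2 (20 mol %), CH2Cl2, 25 °C; then nBuLi, THF–hexane, −78 °C; (CH2O)n, 25 °C; aq. HCl
Reagents that add atoms: trimethylaluminium, C[Al](C)C; formaldehyde (as paraformaldehyde), C=O
Why: Negishi zirconium-catalysed carboalumination adds methyl and aluminium syn across the terminal alkyne with aluminium at the terminus, and the alanate is hydroxymethylated with retention, so the trisubstituted allylic alcohol is obtained as the (E)-isomer only, which the later chair transition state requires.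

Step 3
Reactants: 5 (R)-malic acid
Product: 7 (3R)-3-hydroxy-4-methoxy-4-oxobutanoic acid, via trifluoroacetylated anhydride 6 (not isolated)
Conditions: (CF3CO)2O, 0 → 25 °C; evaporate; MeOH, 25 °C
Reagents that add atoms: methanol, CO
Why: Regioselective anhydride alcoholysis: methanol opens the cyclic anhydride at the more electrophilic carbonyl next to the acylated oxygen and also removes the trifluoroacetate, so only the carboxyl beside the untouched stereocentre becomes the methyl ester.

Step 4
Reactants: 7 (3R)-3-hydroxy-4-methoxy-4-oxobutanoic acid; 4 (2E)-3,6-dimethylhepta-2,6-dien-1-ol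
Product: 8 4-[(2E)-3,6-dimethylhepta-2,6-dien-1-yl] 1-methyl (2R)-2-hydroxybutanedioate
Conditions: DCC, DMAP (10 mol %), CH2Cl2, 0 → 25 °C
Reagents that add atoms: none
Why: Steglich esterification of the free CH2CO2H group, in which the primary allylic alcohol outcompetes the hindered secondary hydroxyl next to the ester.

Step 5
Reactants: 8 4-[(2E)-3,6-dimethylhepta-2,6-dien-1-yl] 1-methyl (2R)-2-hydroxybutanedioate
Product: 10 (2S,3R)-2-[(3S)-3,6-dimethylhepta-1,6-dien-3-yl]-3-hydroxy-4-methoxy-4-oxobutanoic acid, via dilithium dianion 9 (not isolated)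
Conditions: LiN(iPr)2 (2.3 equiv), THF, −78 → 25 °C; aq. HCl
Reagents that add atoms: none
Why: Chelated dianion Ireland–Claisen [3,3]-sigmatropic rearrangement forms the C3a–C8a bond: lithium bridging alkoxide and enolate oxygen fixes the enolate geometry and directs bond formation anti to the CO2Me group (the Fráter–Seebach sense), which sets C-3a from the bought carbinol, and the chair transition state with the (E)-alkene (chain equatorial, methyl axial) sets the quaternary C-8a.

Step 6
Reactants: 10 (2S,3R)-2-[(3S)-3,6-dimethylhepta-1,6-dien-3-yl]-3-hydroxy-4-methoxy-4-oxobutanoic acid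
Product: 11 S-ethyl (2S,3R)-2-[(3S)-3,6-dimethylhepta-1,6-dien-3-yl]-3-hydroxy-4-methoxy-4-oxobutanethioate
Conditions: EtSH, DCC, DMAP (cat.), CH2Cl2, 0 °C
Reagents that add atoms: ethanethiol, CCS
Why: Steglich thioesterification, in which the thiol is far more nucleophilic than the hindered secondary hydroxyl, activates the acid for reduction to the aldehyde without passing through the primary alcohol that would lactonise onto the methyl ester.

Step 7
Reactants: 11 S-ethyl (2S,3R)-2-[(3S)-3,6-dimethylhepta-1,6-dien-3-yl]-3-hydroxy-4-methoxy-4-oxobutanethioate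
Product: 12 methyl (2R,3S,4S)-4-ethenyl-3-formyl-2-hydroxy-4,7-dimethyloct-7-enoate
Conditions: Et3SiH, Pd/CaCO3 poisoned by Pb(OAc)2 (Lindlar catalyst, 5 mol % Pd), acetone, 25 °C
Reagents that add atoms: none
Why: Fukuyama reduction stops cleanly at the aldehyde under neutral conditions, so the methyl ester, both alkenes and the α-stereocentre are preserved.

Step 8
Reactants: 12 methyl (2R,3S,4S)-4-ethenyl-3-formyl-2-hydroxy-4,7-dimethyloct-7-enoate
Product: 13 methyl (2R)-2-hydroxy-2-[(1S,2S)-2-methyl-2-(3-methylbut-3-en-1-yl)-5-oxocyclopentyl]acetate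
Conditions: [Rh(nbd)(dppe)]BF4 (5 mol %, activated by H2), acetone, 25 °C
Reagents that add atoms: none
Why: Rhodium-catalysed intramolecular hydroacylation of a 4-pentenal (aldehyde C–H activation, insertion of the vinyl group, reductive elimination) closes the cyclopentanone at C2–C3; 3,3-disubstitution favours cyclisation over decarbonylation and the isopropenyl group is too remote to react.

Step 9
Reactants: 13 methyl (2R)-2-hydroxy-2-[(1S,2S)-2-methyl-2-(3-methylbut-3-en-1-yl)-5-oxocyclopentyl]acetate
Product: 15 (3R,3aS,4S,6aR)-3-hydroxy-4-methyl-4-(3-methylbut-3-en-1-yl)-6a-(propan-2-yl)hexahydro-2H-cyclopenta[b]furan-2-one, via hydroxy ester 14 (not isolated)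
Conditions: iPrMgCl (3.5 equiv), CeCl3 (3.5 equiv), THF, −78 → 25 °C; aq. NH4Cl
Reagents that add atoms: isopropylmagnesium chloride, CC(C)[Mg]Cl
Why: Organocerium 1,2-addition (CeCl3 suppresses enolisation and β-hydride reduction) occurs on the ketone face opposite the adjacent side chain, which sets C-3 with its hydroxyl cis to that chain, and only this diastereomer can lactonise onto the methyl ester.

Step 10
Reactants: 15 (3R,3aS,4S,6aR)-3-hydroxy-4-methyl-4-(3-methylbut-3-en-1-yl)-6a-(propan-2-yl)hexahydro-2H-cyclopenta[b]furan-2-one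
Product: 16 (3R,3aS,4S,6aR)-4-methyl-4-(3-methylbut-3-en-1-yl)-6a-(propan-2-yl)hexahydro-2H-cyclopenta[b]furan-2,3-diol (both anomers)
Conditions: iBu2AlH (2.5 equiv), CH2Cl2, −78 °C; aq. KNaC4H4O6
Reagents that add atoms: none
Why: Partial reduction of the γ-lactone stops at the lactol because the tetrahedral aluminate is stable at −78 °C, and the alkenes are inert.

Step 11
Reactants: 16 (3R,3aS,4S,6aR)-4-methyl-4-(3-methylbut-3-en-1-yl)-6a-(propan-2-yl)hexahydro-2H-cyclopenta[b]furan-2,3-diol
Product: 18 (1R,2S,3S)-2-[(1S)-1-hydroxyprop-2-en-1-yl]-3-methyl-3-(3-methylbut-3-en-1-yl)-1-(propan-2-yl)cyclopentan-1-ol, via hydroxy aldehyde 17 (not isolated)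
Conditions: Ph3PCH3Br (5 equiv), KOtBu (4.8 equiv), THF, 0 → 50 °C
Reagents that add atoms: methyltriphenylphosphonium bromide, C[P+](c1ccccc1)(c1ccccc1)c1ccccc1.[Br-]
Why: Wittig methylenation of the lactol through its open hydroxy-aldehyde form, as practised on unprotected sugar lactols, unveils the vinyl carbinol and frees the tertiary hydroxyl.

Step 12
Reactants: 18 (1R,2S,3S)-2-[(1S)-1-hydroxyprop-2-en-1-yl]-3-methyl-3-(3-methylbut-3-en-1-yl)-1-(propan-2-yl)cyclopentan-1-ol
Product: 19 (3R,3aS,4S,8aS)-6,8a-dimethyl-3-(propan-2-yl)-1,2,3,3a,4,7,8,8a-octahydroazulene-3,4-diol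
Conditions: second-generation Grubbs catalyst (H2IMes)(PCy3)Cl2Ru=CHPh (5 mol %), CH2Cl2 (0.005 M), 40 °C
Reagents that add atoms: none
Why: Ring-closing metathesis between the vinyl carbinol and the 1,1-disubstituted alkene forms the trisubstituted C5=C6 bond of the trans-fused seven-membered ring with loss of ethene; no other alkene is present and no stereocentre is touched.

Step 13
Reactants: 19 (3R,3aS,4S,8aS)-6,8a-dimethyl-3-(propan-2-yl)-1,2,3,3a,4,7,8,8a-octahydroazulene-3,4-diol; 20 4-methoxybenzoyl chloride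
Product: 21 (3R,3aS,4S,8aS)-3-hydroxy-6,8a-dimethyl-3-(propan-2-yl)-1,2,3,3a,4,7,8,8a-octahydroazulen-4-yl 4-methoxybenzoate
Conditions: Et3N, DMAP (cat.), CH2Cl2, 0 → 25 °C
Reagents that add atoms: none
Why: DMAP-catalysed acylation takes place only at the secondary allylic hydroxyl, since the tertiary hydroxyl is too hindered to react.

**Compound list**

1 | hex-5-yn-2-one | CC(=O)CCC#C | starting material
2 | 2-methylhex-1-en-5-yne | C=C(C)CCC#C | intermediate
3 | [(1E)-2,5-dimethylhexa-1,5-dien-1-yl]dimethylalumane | C[Al](C)/C=C(\C)CCC(C)=C | intermediate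
4 | (2E)-3,6-dimethylhepta-2,6-dien-1-ol | OC/C=C(\C)CCC(C)=C | intermediate
5 | (R)-malic acid, (2R)-2-hydroxybutanedioic acid | O[C@H](CC(O)=O)C(O)=O | starting material
6 | (3R)-2,5-dioxooxolan-3-yl trifluoroacetate | O=C1C[C@@H](OC(=O)C(F)(F)F)C(=O)O1 | intermediate
7 | (3R)-3-hydroxy-4-methoxy-4-oxobutanoic acid | COC(=O)[C@H](O)CC(O)=O | intermediate
8 | 4-[(2E)-3,6-dimethylhepta-2,6-dien-1-yl] 1-methyl (2R)-2-hydroxybutanedioate | COC(=O)[C@H](O)CC(=O)OC/C=C(\C)CCC(C)=C | intermediate
9 | dilithium alkoxide ester enolate of 8 (enolate oxygen cis to the alkoxide-bearing carbon) | COC(=O)[C@H]([O-])/C=C(\[O-])OC/C=C(\C)CCC(C)=C.[Li+].[Li+] | intermediate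
10 | (2S,3R)-2-[(3S)-3,6-dimethylhepta-1,6-dien-3-yl]-3-hydroxy-4-methoxy-4-oxobutanoic acid | OC(=O)[C@H]([C@@H](O)C(=O)OC)[C@](C)(C=C)CCC(C)=C | intermediate
11 | S-ethyl (2S,3R)-2-[(3S)-3,6-dimethylhepta-1,6-dien-3-yl]-3-hydroxy-4-methoxy-4-oxobutanethioate | CCSC(=O)[C@H]([C@@H](O)C(=O)OC)[C@](C)(C=C)CCC(C)=C | intermediate
12 | methyl (2R,3S,4S)-4-ethenyl-3-formyl-2-hydroxy-4,7-dimethyloct-7-enoate | O=C[C@H]([C@@H](O)C(=O)OC)[C@](C)(C=C)CCC(C)=C | intermediate
13 | methyl (2R)-2-hydroxy-2-[(1S,2S)-2-methyl-2-(3-methylbut-3-en-1-yl)-5-oxocyclopentyl]acetate | COC(=O)[C@H](O)[C@H]1C(=O)CC[C@]1(C)CCC(C)=C | intermediate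
14 | methyl (2R)-2-hydroxy-2-[(1S,2R,5S)-2-hydroxy-5-methyl-5-(3-methylbut-3-en-1-yl)-2-(propan-2-yl)cyclopentyl]acetate | COC(=O)[C@H](O)[C@H]1[C@](O)(C(C)C)CC[C@]1(C)CCC(C)=C | intermediate
15 | (3R,3aS,4S,6aR)-3-hydroxy-4-methyl-4-(3-methylbut-3-en-1-yl)-6a-(propan-2-yl)hexahydro-2H-cyclopenta[b]furan-2-one | O=C1O[C@@]2(C(C)C)CC[C@](C)(CCC(C)=C)[C@H]2[C@H]1O | intermediate
16 | (3R,3aS,4S,6aR)-4-methyl-4-(3-methylbut-3-en-1-yl)-6a-(propan-2-yl)hexahydro-2H-cyclopenta[b]furan-2,3-diol (both anomers) | OC1O[C@@]2(C(C)C)CC[C@](C)(CCC(C)=C)[C@H]2[C@H]1O | intermediate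
17 | (2R)-2-hydroxy-2-[(1S,2R,5S)-2-hydroxy-5-methyl-5-(3-methylbut-3-en-1-yl)-2-(propan-2-yl)cyclopentyl]acetaldehyde | O=C[C@H](O)[C@H]1[C@](O)(C(C)C)CC[C@]1(C)CCC(C)=C | intermediate
18 | (1R,2S,3S)-2-[(1S)-1-hydroxyprop-2-en-1-yl]-3-methyl-3-(3-methylbut-3-en-1-yl)-1-(propan-2-yl)cyclopentan-1-ol | C=C[C@H](O)[C@H]1[C@](O)(C(C)C)CC[C@]1(C)CCC(C)=C | intermediate
19 | (3R,3aS,4S,8aS)-6,8a-dimethyl-3-(propan-2-yl)-1,2,3,3a,4,7,8,8a-octahydroazulene-3,4-diol | O[C@H]1C=C(C)CC[C@@]2(C)CC[C@@](O)(C(C)C)[C@H]12 | intermediate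
20 | 4-methoxybenzoyl chloride | COc1ccc(C(Cl)=O)cc1 | starting material
21 | (3R,3aS,4S,8aS)-3-hydroxy-6,8a-dimethyl-3-(propan-2-yl)-1,2,3,3a,4,7,8,8a-octahydroazulen-4-yl 4-methoxybenzoate | COc1ccc(C(=O)O[C@H]2C=C(C)CC[C@@]3(C)CC[C@@](O)(C(C)C)[C@H]23)cc1 | target

**Totals**

Total step count: 13.
Longest linear sequence: 12 steps (steps 1, 2 and 4–13, from hex-5-yn-2-one); the malic acid branch is 11 steps.

**The three steps most likely to fail**

Step 5 (dianion Ireland–Claisen). The malate dianion may decompose on warming before it rearranges, and facial or chair/boat control at the hindered quaternary centre may be incomplete. The fallback sets out from 8 and comes back at 10. Chelation control is given up: 8 is silylated (tBuMe2SiCl, imidazole, DMF) to the silyl ether F1. Its (Z)-silyl ketene acetal (silyloxy cis to the substituted carbon, the same geometry as in the chelate) is formed by internal quench with LiN(iPr)2 and Me3SiCl in THF–DMPU at −78 °C. This neutral species rearranges at 25–60 °C to the silyl-protected acid F2, where the face is chosen by allylic strain next to the silyloxy carbon; any minor diastereomer is removed by chromatography. HF·pyridine in THF then frees the hydroxyl and gives 10.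

Step 9 (isopropyl addition to the hindered, enolisable β-hydroxy ketone). Enolisation, reduction by β-hydride transfer or attack on the ester may win even with CeCl3. The fallback sets out from 13 and comes back at 15. The preformed polar organometallic is replaced by a samarium Barbier coupling: SmI2 and 2-iodopropane in THF–HMPA at 25 °C generate the isopropyl nucleophile by single-electron reduction in the presence of the samarium-bound ketone. This medium is essentially non-basic, and the resulting tertiary alkoxide again closes onto the methyl ester to give 15 after acidic work-up.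

Step 11 (Wittig methylenation of the unprotected α-hydroxy lactol). The open aldehyde is present in low concentration beside a tertiary alkoxide, and the basic ylide can epimerise the carbinol carbon next to it. The fallback sets out from 16 and comes back at 18. A two-stage Peterson olefination is used instead: excess Me3SiCH2MgCl in THF at 0 °C, a far less basic and more nucleophilic reagent, adds to the open form to give the β-hydroxysilane F3. KH in THF at 25 °C then brings about syn-elimination to the vinyl carbinol 18.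

**Further compounds**

F1 | step 5 | 4-[(2E)-3,6-dimethylhepta-2,6-dien-1-yl] 1-methyl (2R)-2-[(tert-butyldimethylsilyl)oxy]butanedioate | COC(=O)[C@H](O[Si](C)(C)C(C)(C)C)CC(=O)OC/C=C(\C)CCC(C)=C
F2 | step 5 | (2S,3R)-3-[(tert-butyldimethylsilyl)oxy]-2-[(3S)-3,6-dimethylhepta-1,6-dien-3-yl]-4-methoxy-4-oxobutanoic acid | OC(=O)[C@H]([C@@H](O[Si](C)(C)C(C)(C)C)C(=O)OC)[C@](C)(C=C)CCC(C)=C
F0 | step 9 | none | none
F3 | step 11 | (1R,2S,3S)-2-[(1R)-1,2-dihydroxy-3-(trimethylsilyl)propyl]-3-methyl-3-(3-methylbut-3-en-1-yl)-1-(propan-2-yl)cyclopentan-1-ol (both epimers at the silyl-side carbinol) | C[Si](C)(C)CC(O)[C@H](O)[C@H]1[C@](O)(C(C)C)CC[C@]1(C)CCC(C)=C
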